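You have two numbers to find and one choice to make.

| flask | substrate | precatalyst | temperature | remark | time |
|---|---|---|---|---|---|
| noon | 42 mM (fed, over 50 min) | 0.88 mM | 8 °C | run made earlier; the fed solution adds 0.25 times the starting volume |  |
| winter | 42 mM (fed, over 50 min) | 3.3 mM | 24 °C | run made earlier; the fed solution adds 0.25 times the starting volume |  |
| east | 42 mM (fed, over 50 min) | 2.6 mM |  | at 0 °C until 50 min, from then on at 30 °C; the fed solution adds 0.25 times the starting volume | 3.0 h |
| south-west | 42 mM (fed, over 80 min) | 0.80 mM |  | at 0 °C throughout; the fed solution adds 0.25 times the starting volume | 3.0 h |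

| noon: time / min | noon: target / % | winter: time / min | winter: target / % |
|---|---|---|---|
| 8.00 | 0.4 | 6.00 | 0.6 |
| 25.0 | 0 | 12.0 | 2.3 |
| 40.0 | 0.7 | 15.0 | 2.7 |
| 60.0 | 2.9 | 25.0 | 12.7 |
| 90.0 | 2.5 | 30.0 | 17.4 |

(scatter of a reading: 1 percentage point)

- the flask that ends with the higher amount of target, in percent of the substrate charged, or "neither" when 2 percentage points or less lies between them (east / south-west / neither)
- final target, as a percentage of the substrate charged, in east
- final target, as a percentage of the substrate charged, in south-west

- every charge counts on the volume at the start, and the solution that is fed holds the whole dose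
- what was read earlier has a scatter of 1 percentage point, one standard deviation
- percentages count the whole charge, also what has not yet gone in

1. Take first the main step by itself. Winter's substrate enters steadily, so the fraction of the charge that has entered by time t is t/t_f, where t_f is the dosing time. If it is consumed at first order with rate constant k, the target fraction is P = k t·t/(2 t_f). Winter's last reading gives k = 0.0193 /min, a half-life of 35.9 min. At that speed, east's warm stretch of 130 min holds 3.63 half-lives, and this step by itself points to a yield near completion.

2. Now suppose that the catalyst stops. Noon reads 2.9% at 60.0 min and 2.5% at 90.0 min, a change smaller than the scatter, although its feed has ended. So count the turnover number N = 2.21, target formed per precatalyst charged, read at winter's 30.0 min and still rising there. Noon's reading at 60.0 min gives 1.38.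

3. Solve east at both ends. I assume that east's catalyst gives the count read in winter, although the temperatures differ; if it then stops, east ends at 13.7%. If the count keeps growing with the square of the time until the feed ends, east ends at 38.1%. Joining them by their geometric mean, I commit to 22.8%.

4. South-west stands at 0 °C for 3.0 h, and I assume for its catalyst the count of noon, the colder run, which makes 2.64%. By my reckoning east leads by more than the margin.

The forecast also says east, but it puts east higher than I do, at 88% (55% to 99%), with south-west at 1.5% (0.6% to 3.5%), and it notes that “noon plateau hints at possible catalyst death”.

The simulation gives east: east 26.3%, south-west 2.73%.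

    substrate + free catalyst ⇌ catalyst intermediate A (K = 7.80 /M, k = 250 /M/h, Ea = 60.0 kJ/mol, ΔH = −15.0 kJ/mol)
    catalyst intermediate A → catalyst intermediate B (k = 68.0 /h, Ea = 83.0 kJ/mol)
    catalyst intermediate B ⇌ free catalyst + target (K = 0.0420 M, k = 14.0 /h, Ea = 80.0 kJ/mol, ΔH = 19.0 kJ/mol)
    precatalyst → free catalyst (k = 0.190 /h, Ea = 81.0 kJ/mol)
    free catalyst → spent catalyst (k = 0.110 /h, Ea = 87.0 kJ/mol)
    2 substrate → homo dimer (k = 12.0 /M/h, Ea = 54.0 kJ/mol)
    (constants at 0 °C)

East's target comes to 4.24 turnovers, twice winter's count of 2.21, and between 0.833 h and 1.50 h east gained 48 percentage points of homo dimer, counted by the substrate it holds, against 24 points of target. The repeat of south-west at 25 °C gives 9.95%, which is 5.22 turnovers, with spent catalyst at 99.8% of the catalyst charged.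

The readings are calculated from invented constants; the scatter is artificial.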